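Atom labels: ring A is the benzene ring (C3a, C4, C5, C6, C7, C7a). Ring B is the dihydrofuran ring (O1, C2, C3, C3a, C7a). The side chain on C2 is C1' (methine), C2' (CH2O) and C3' (methyl).

## Analysis of the target

Target 9 consists of two (E)-p-coumaric acid units joined through one C5 unit. Ring A bears the free (E)-acrylic acid at C5 and is fused to ring B. C2 bears the chain C1'H(C3'H3)–C2'H2–O, whose oxygen is acylated by the second p-coumaroyl unit with its phenol free. The two stereocentres, C2 (S, in ring B) and C1' (S, outside the ring), are vicinal. In the zig-zag C2'–C1'–C2–C3 the methyl group C3' and O1 stand on the same side (syn).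

The plan rests on one feature: C3, C2, C1', C2' and C3' are the carbon skeleton of isoprene. This unit is tied to two neighbouring positions of ring A by the bonds C3–C3a and, through the phenol oxygen on C7a, O1–C2. Ring B is therefore one alkene of isoprene laid across the ortho carbon and the oxygen of a phenol, and the side chain is the other alkene after anti-Markovnikov addition of H and O.

The sensitive groups are:
- two cinnamoyl acceptors, which are reduced by hydrides, by metal-catalysed boranes and by hydrogenation;
- a free phenol and a free acid;
- the ester between the halves, which does not survive hydroxide or alkoxide;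
- ring B, which aromatises if an exocyclic alkene migrates into it.

Any intermediate with a carbonyl group at C2' would have an acidic C1'–H and O1 as a β-leaving group, so epimerisation and E1cB ring opening threaten routes at that oxidation level. The difficulty is control rather than size. C1' sits on a freely rotating chain with only H, CH3 and CH2O to tell apart. Three acidic OH functions must be differentiated, and two nearly identical cinnamoyl units must end up in different places without protecting-group overhead.

## Retrosynthetic reasoning

**Disconnection 1, C5–Cβ of the acrylic acid (9 to 7 + 8).** This bond is made last, by a Mizoroki–Heck reaction of aryl bromide 7 with acrylic acid 8 itself. The free cinnamic acid is the one group that the earlier operations do not tolerate. It would suffer conjugate reduction under metal-catalysed hydroboration, and it would compete with 6 as the acid partner in the esterification. A bromine at C5 is silent through all of this, so no ester protection and no deprotection are needed. The forward reaction must couple an electron-rich aryl bromide with 8 faster than with the β-substituted alkene of the coumarate already present.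

**Disconnection 2, the alkyl–oxygen bond C2'–O of the ester (7 to 5 + 6).** The ester is cut on the alkyl side, not at the acyl carbon. Activating the carboxyl group of 6 would require masking its phenol, since otherwise 6 acylates itself. Activating the primary alcohol 5 under Mitsunobu conditions lets the acidity gap between the acid and the phenol of 6 do the selection. Displacement occurs at C2', one atom away from C1', so no stereocentre is at risk.

**Disconnection 3, C2'–O and C1'–H (5 to 3 by way of 4).** The side chain is the anti-Markovnikov hydrate of an isopropenyl group. This removes C1' as an independent problem, because C2 controls it by 1,2-induction. The required relation is syn. The uncatalysed dialkylborane reaction is anti-selective for this alkene type and is the wrong tool. The rhodium-catalysed variant has the opposite facial preference and is planned, giving boronate 4 and then 5.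

**Disconnection 4, the key one, C3–C3a and O1–C2 (3 to 1 + 2).** Both bonds that tie the C5 unit to ring A are cut at once. Cutting only one of them, or O1–C7a, leaves an acyclic chain whose carbinol stereocentre must be made in a separate sequence. Cutting both leads directly to isoprene 2 and the commercial dihalophenol 1. In one sentence: an enantioselective palladium-catalysed [3+2] heteroannulation lays 2 across the carbon–iodine and O–H bonds of 1. The forward step has to form ring B, set C2, deliver all five side-chain carbons, and leave the bromine of 1 untouched. The halogen pair of 1 programmes the two palladium events of the route, iodine for step 1 and bromine for step 4.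

## Alternatives that were turned down

**Alternative 1: (the textbook route)**
- Disconnection: C1'–C2 by aldol and O1–C7a by aryl ether formation.
- Forward key step: a boron-mediated Evans syn aldol of (R)-4-benzyl-3-propionyloxazolidin-2-one A1 with 2-(2,5-dibromophenyl)acetaldehyde A2 gives the syn adduct A3. Reductive removal of the auxiliary gives (2S,3S)-4-(2,5-dibromophenyl)-2-methylbutane-1,3-diol A4. A copper-catalysed intramolecular O-arylation then gives 5.
- Reason turned down: stereocontrol is dependable, but ring and stereocentres are made in separate operations with a stoichiometric auxiliary. A2 is an easily enolised, self-condensing aldehyde that itself needs several steps. A3 is a β-hydroxy carbonyl compound prone to retro-aldol and epimerisation. The ring closure must distinguish two hydroxyl groups and two bromines. Roughly three times as many steps would be spent to reach 5.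

**Alternative 2:**
- Disconnection: O1–C2 and C1'–C2', with both stereocentres and ring B made in one step.
- Forward key step: an enantioselective Wacker-type oxypalladation/alkoxycarbonylation with divalent palladium converts (E)-4-bromo-2-(but-2-en-1-yl)phenol A5 into methyl (R)-2-[(S)-5-bromo-2,3-dihydro-1-benzofuran-2-yl]propanoate A6. This is followed by ester reduction to 5.
- Reason turned down: the alkylpalladium intermediate on C1' has β-hydrogens on C3' and C2, so elimination competes with carbonyl insertion. Phenols can add to the alkene by a syn or an anti pathway depending on ligand and halide. (E)-A5 leads to the right C1' epimer only by the anti pathway, so the relative configuration is not secured by the substrate. Enantiocontrol in this reaction class depends on more highly substituted alkenes. A6 is exactly the β-aryloxy ester that can epimerise and ring-open, and it costs an extra reduction.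

**Alternative 3:**
- Disconnection: C3–C3a by ortho C–H alkylation and O1–C7a at the ipso carbon.
- Forward key step: a Catellani-type annulation of methyl (E)-3-(4-iodophenyl)acrylate A7 with the enantiopure epoxide (R)-2-[(S)-1-(tert-butyldimethylsilyloxy)propan-2-yl]oxirane A8 gives dihydrobenzofuran A9.
- Reason turned down: the step sets no stereocentre, so both must be built into A8 by a multistep chiral-pool sequence that includes a diastereoselective epoxide construction. The cost moves into the precursor. A7 has no ortho substituent, so a second ortho alkylation competes before the mediator is extruded. The cinnamate units of A7 and A9 are themselves terminating partners for the arylpalladium species. Silyl and methyl ester removal would follow.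

Key step: step 1

Remark on the chemistry: the ligand antipode that gives (S)-3 is assigned by analogy with known isoprene annulations of this type. Both antipodes are equally accessible, and the ligand is not counted as a step.

## Route

Step 1
Reactants: 1 4-bromo-2-iodophenol; 2 isoprene (2-methylbuta-1,3-diene)
Product: 3 (2S)-5-bromo-2-(prop-1-en-2-yl)-2,3-dihydro-1-benzofuran
Conditions: Pd2(dba)3·CHCl3 (2.5 mol %), chiral sulfinamide monophosphine ligand (Sadphos family, TY-Phos type, antipode for S, 10 mol %), NaOPh (2 equiv), 2 (4 equiv), toluene, sealed tube, 50 °C
Reagents that add atoms: none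
Why: This is a Larock heteroannulation of a 1,3-diene in its enantioselective Heck/Tsuji–Trost form, a reaction type shown on o-halophenols with isoprene itself. Zerovalent palladium inserts into the carbon–iodine bond of 1 much faster than into the carbon–bromine bond, and the arylpalladium adds across the unsubstituted vinyl group of 2 with the aryl carbon going to the terminal CH2, which forms C3–C3a. Palladium is thereby placed on C2 as an η3-allyl unit over C2, C1' and the terminal CH2, while the methyl group of 2 steers insertion away from its own alkene for steric reasons and ends up on the central allyl carbon. The phenoxide oxygen then attacks the internal allyl terminus C2 and closes ring B in a 5-exo mode (O1–C2), whereas attack at the CH2 terminus would need a seven-membered ring. C2 is the only new stereocentre and is under ligand control: the two diastereomeric allyl complexes exchange faces by η3–η1–η3 slippage at the unsubstituted CH2 terminus, so both are funnelled through the faster carbon–oxygen bond formation to (S)-3. The step needs site selectivity (iodine before bromine), regioselectivity on the diene and 1,2- rather than 1,4-capture, and these are secured by the halogen pair of 1, the methyl group of 2 and the ring size respectively. NaOPh takes up the hydrogen iodide, and the moderate temperature keeps the electron-rich aryl bromide of 3 out of the catalytic cycle.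

Step 2
Reactants: 3 (2S)-5-bromo-2-(prop-1-en-2-yl)-2,3-dihydro-1-benzofuran
Product: 5 (2S)-2-[(2S)-5-bromo-2,3-dihydro-1-benzofuran-2-yl]propan-1-ol, via alkyl catecholboronate 4 (not isolated)
Conditions: catecholborane (3 equiv), RhCl(PPh3)3 (3 mol %), THF, 20 °C; then 3 M NaOH, 30% H2O2, 0 °C to rt
Reagents that add atoms: catecholborane, [H]B1Oc2ccccc2O1 (boron and catecholate of 4); hydrogen peroxide, OO (oxygen of 5)
Why: Rhodium-catalysed hydroboration puts boron on the terminal carbon C2' and hydrogen on C1', and the oxidation proceeds with retention. With C2–H eclipsing the C=CH2 bond, the alkene binds rhodium on the face anti to the C2–O1 bond, its best σ-acceptor; this is the syn-selective mode known for ethers of the type CH2=C(CH3)–CH(OR)R' and is opposite to the anti preference of uncatalysed dialkylboranes, so (S)-C2 should give (S)-C1'. The aryl bromide and the ring ether are inert, and any minor C1' epimer would be removed by chromatography at 5.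

Step 3
Reactants: 5 (2S)-2-[(2S)-5-bromo-2,3-dihydro-1-benzofuran-2-yl]propan-1-ol; 6 (E)-4-hydroxycinnamic acid (p-coumaric acid)
Product: 7 (2S)-2-[(2S)-5-bromo-2,3-dihydro-1-benzofuran-2-yl]propyl (2E)-3-(4-hydroxyphenyl)prop-2-enoate
Conditions: 6 (1.2 equiv), PPh3 (1.3 equiv), DIAD (1.3 equiv, slow addition), THF, 0 °C to rt
Reagents that add atoms: none
Why: Mitsunobu esterification activates the primary alcohol and not the acid, so only the carboxylic acid of 6 (about five pKa units more acidic than its phenol) protonates the betaine and attacks as carboxylate, a chemoselectivity known for unprotected hydroxycinnamic acids. Substitution takes place at C2', so C1' and C2 are untouched and the (E)-alkene is not affected.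

Step 4
Reactants: 7 (2S)-2-[(2S)-5-bromo-2,3-dihydro-1-benzofuran-2-yl]propyl (2E)-3-(4-hydroxyphenyl)prop-2-enoate; 8 acrylic acid
Product: 9 (2E)-3-[(2S)-2-{(2S)-1-[(2E)-3-(4-hydroxyphenyl)prop-2-enoyloxy]propan-2-yl}-2,3-dihydro-1-benzofuran-5-yl]prop-2-enoic acid (target)
Conditions: Pd(OAc)2 (5 mol %), P(o-tol)3 (12 mol %), Et3N (4 equiv), 8 (2 equiv), DMF, 90 °C; then aq. citric acid
Reagents that add atoms: none
Why: In this Mizoroki–Heck reaction of a p-alkoxyaryl bromide with acrylic acid, syn carbopalladation and syn β-hydride elimination give the (E)-cinnamic acid directly. The unsubstituted terminus of 8 reacts far faster than the β-aryl-substituted alkene of the coumarate. The phenol, the ester and both stereocentres (neither C–H is acidic) tolerate Et3N at this temperature.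

## Compound list

1 | 4-bromo-2-iodophenol | Oc1ccc(Br)cc1I | starting material
2 | isoprene (2-methylbuta-1,3-diene) | C=CC(C)=C | starting material
3 | (2S)-5-bromo-2-(prop-1-en-2-yl)-2,3-dihydro-1-benzofuran | C=C(C)[C@@H]1Cc2cc(Br)ccc2O1 | intermediate
4 | 2-{(2S)-2-[(2S)-5-bromo-2,3-dihydro-1-benzofuran-2-yl]propyl}-1,3,2-benzodioxaborole | C[C@@H](CB1Oc2ccccc2O1)[C@@H]1Cc2cc(Br)ccc2O1 | intermediate
5 | (2S)-2-[(2S)-5-bromo-2,3-dihydro-1-benzofuran-2-yl]propan-1-ol | C[C@@H](CO)[C@@H]1Cc2cc(Br)ccc2O1 | intermediate
6 | (E)-4-hydroxycinnamic acid (p-coumaric acid) | O=C(O)/C=C/c1ccc(O)cc1 | starting material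
7 | (2S)-2-[(2S)-5-bromo-2,3-dihydro-1-benzofuran-2-yl]propyl (2E)-3-(4-hydroxyphenyl)prop-2-enoate | C[C@@H](COC(=O)/C=C/c1ccc(O)cc1)[C@@H]1Cc2cc(Br)ccc2O1 | intermediate
8 | acrylic acid | C=CC(=O)O | starting material
9 | (2E)-3-[(2S)-2-{(2S)-1-[(2E)-3-(4-hydroxyphenyl)prop-2-enoyloxy]propan-2-yl}-2,3-dihydro-1-benzofuran-5-yl]prop-2-enoic acid | C[C@@H](COC(=O)/C=C/c1ccc(O)cc1)[C@@H]1Cc2cc(/C=C/C(=O)O)ccc2O1 | target

## Step count and least certain steps

Total steps: 4. Longest linear sequence: 4 (1 to 3 to 5 to 7 to 9). No protecting group is used.

**Step 1 (key step).**
- Risk: the most likely failure is loss of enantiocontrol. Iodide may stay bound to palladium and open a less organised pathway for the carbon–oxygen bond formation, since the closest precedents start from bromides.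
- Second risk: palladium may insert into the carbon–bromine bond of the product once 1 is consumed.
- Third risk: partial insertion at the methyl-bearing alkene of the diene.
- Fallback, from 1 back to 3 by the biomimetic order of events:
  - Suzuki–Miyaura coupling at the carbon–iodine bond with 3-methylbut-2-enylboronic acid pinacol ester would give 4-bromo-2-(3-methylbut-2-en-1-yl)phenol F1. Conditions are Pd(OAc)2, a biaryl dialkylphosphine that favours the linear product, K3PO4 and aqueous THF.
  - Shi epoxidation would give 4-bromo-2-{[(2R)-3,3-dimethyloxiran-2-yl]methyl}phenol F2. It uses the fructose-derived ketone antipode that gives the R epoxide, KHSO5, K2CO3 buffer and MeCN–dimethoxymethane–water at 0 °C.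
  - In the basic buffer the phenoxide of F2 opens the epoxide at the secondary carbon (5-exo-tet, inversion) to give 2-[(2S)-5-bromo-2,3-dihydro-1-benzofuran-2-yl]propan-2-ol F3.
  - Dehydration toward a methyl group with methyl N-(triethylammoniosulfonyl)carbamate in warm toluene comes back to 3.

**Step 2.**
- Risk: poor facial selectivity, because the oxygen and carbon substituents on C2 are tied back in ring B and may differ less than in the acyclic models.
- Second risk: rhodium hydride may cause alkene migration toward the aromatised ring, or simple hydrogenation of the alkene.
- Fallback, from 3 back to 5, moving stereocontrol from the substrate to a chiral catalyst: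
  - Copper hydride hydroboration would give the isolable 2-{(2S)-2-[(2S)-5-bromo-2,3-dihydro-1-benzofuran-2-yl]propyl}-4,4,5,5-tetramethyl-1,3,2-dioxaborolane F4. Conditions are CuCl, KOt-Bu, the DTBM-SEGPHOS antipode matched to the syn product and pinacolborane in THF at rt. F4 can be freed from its epimer.
  - Oxidation with NaBO3·4H2O in THF–water gives 5.

**Step 3.**
- Risk: competing O-alkylation of the phenol of 6 or of 7 when the carboxylate is depleted, which leads to ether formation and oligomers. The β-branching of 5 slows the desired displacement and makes this worse.
- Fallback, from 5 back to 7 by acyl activation of a masked acid: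
  - Carbodiimide coupling of 5 with commercial (E)-4-acetoxycinnamic acid (EDC·HCl, DMAP, CH2Cl2) would give (2S)-2-[(2S)-5-bromo-2,3-dihydro-1-benzofuran-2-yl]propyl (2E)-3-(4-acetoxyphenyl)prop-2-enoate F5.
  - Brief methanolysis of the aryl acetate (catalytic K2CO3, MeOH, 0 °C) gives 7. The aryl acetate is far more reactive than the alkyl cinnamate.

**Step 4.**
- Risk: slow oxidative addition into the electron-rich aryl bromide, with catalyst decay. This gives time for arylation of the coumarate alkene and for polymerisation of 8. Isolating a polar phenol-acid from palladium residues adds difficulty.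
- Fallback, from 5 back to 9, forming the carbon–carbon bond before the sensitive ester exists:
  - Heck reaction of 5 with tert-butyl acrylate (Pd(OAc)2, P(o-tol)3, Et3N, DMF, 90 °C) would give tert-butyl (2E)-3-{(2S)-2-[(2S)-1-hydroxypropan-2-yl]-2,3-dihydro-1-benzofuran-5-yl}prop-2-enoate F6.
  - Mitsunobu esterification with 6 as in step 3 would give the tert-butyl ester of the target F7.
  - CF3CO2H in CH2Cl2 at 0 °C to rt releases 9.

## Further compounds

F1 | step 1 | 4-bromo-2-(3-methylbut-2-en-1-yl)phenol | CC(C)=CCc1cc(Br)ccc1O
F2 | step 1 | 4-bromo-2-{[(2R)-3,3-dimethyloxiran-2-yl]methyl}phenol | CC1(C)O[C@@H]1Cc1cc(Br)ccc1O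
F3 | step 1 | 2-[(2S)-5-bromo-2,3-dihydro-1-benzofuran-2-yl]propan-2-ol | CC(C)(O)[C@@H]1Cc2cc(Br)ccc2O1
F4 | step 2 | 2-{(2S)-2-[(2S)-5-bromo-2,3-dihydro-1-benzofuran-2-yl]propyl}-4,4,5,5-tetramethyl-1,3,2-dioxaborolane | C[C@@H](CB1OC(C)(C)C(C)(C)O1)[C@@H]1Cc2cc(Br)ccc2O1
F5 | step 3 | (2S)-2-[(2S)-5-bromo-2,3-dihydro-1-benzofuran-2-yl]propyl (2E)-3-(4-acetoxyphenyl)prop-2-enoate | C[C@@H](COC(=O)/C=C/c1ccc(OC(C)=O)cc1)[C@@H]1Cc2cc(Br)ccc2O1
F6 | step 4 | tert-butyl (2E)-3-{(2S)-2-[(2S)-1-hydroxypropan-2-yl]-2,3-dihydro-1-benzofuran-5-yl}prop-2-enoate | C[C@@H](CO)[C@@H]1Cc2cc(/C=C/C(=O)OC(C)(C)C)ccc2O1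
F7 | step 4 | tert-butyl (2E)-3-[(2S)-2-{(2S)-1-[(2E)-3-(4-hydroxyphenyl)prop-2-enoyloxy]propan-2-yl}-2,3-dihydro-1-benzofuran-5-yl]prop-2-enoate | C[C@@H](COC(=O)/C=C/c1ccc(O)cc1)[C@@H]1Cc2cc(/C=C/C(=O)OC(C)(C)C)ccc2O1
A1 | alternative 1 | (R)-4-benzyl-3-propionyloxazolidin-2-one | CCC(=O)N1[C@H](Cc2ccccc2)COC1=O
A2 | alternative 1 | 2-(2,5-dibromophenyl)acetaldehyde | O=CCc1cc(Br)ccc1Br
A3 | alternative 1 | (R)-4-benzyl-3-[(2R,3S)-4-(2,5-dibromophenyl)-3-hydroxy-2-methylbutanoyl]oxazolidin-2-one | C[C@@H](C(=O)N1[C@H](Cc2ccccc2)COC1=O)[C@@H](O)Cc1cc(Br)ccc1Br
A4 | alternative 1 | (2S,3S)-4-(2,5-dibromophenyl)-2-methylbutane-1,3-diol | C[C@@H](CO)[C@@H](O)Cc1cc(Br)ccc1Br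
A5 | alternative 2 | (E)-4-bromo-2-(but-2-en-1-yl)phenol | C/C=C/Cc1cc(Br)ccc1O
A6 | alternative 2 | methyl (R)-2-[(S)-5-bromo-2,3-dihydro-1-benzofuran-2-yl]propanoate | C[C@@H](C(=O)OC)[C@@H]1Cc2cc(Br)ccc2O1
A7 | alternative 3 | methyl (E)-3-(4-iodophenyl)acrylate | COC(=O)/C=C/c1ccc(I)cc1
A8 | alternative 3 | (R)-2-[(S)-1-(tert-butyldimethylsilyloxy)propan-2-yl]oxirane | C[C@@H](CO[Si](C)(C)C(C)(C)C)[C@@H]1CO1
A9 | alternative 3 | methyl (2E)-3-{(2S)-2-[(2S)-1-(tert-butyldimethylsilyloxy)propan-2-yl]-2,3-dihydro-1-benzofuran-5-yl}prop-2-enoate | C[C@@H](CO[Si](C)(C)C(C)(C)C)[C@@H]1Cc2cc(/C=C/C(=O)OC)ccc2O1
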